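## The problem

Atoms are numbered C1 (ring ketone), C2, C3 (enol-ether carbon), C4 (bearing methyl C15), C5, C6 (ester carbinol), C7, C8 (lactone carbinol), C9, C10 (quaternary, bearing methyl C14), then C11, C12 and methylene C13 for the lactone. The target is a ten-membered carbocycle (C1–C10) in which an oxygen bridges C3 and C10, so that C10–O–C3=C2–C1(=O) is a 3(2H)-furanone inside the ring. A Z-trisubstituted C4=C5 alkene is conjugated to the furanone, an α-methylene-γ-butyrolactone is trans-fused across C7–C8, and O6 carries a (2R,3R)-epoxyangelate. Four ring stereocentres (C6, C7, C8, C10) and two side-chain centres must be set. C10 is quaternary and isolated, so it has to be brought in alone. C6 and C8 are a 1,3-anti pair, so one can be relayed from the other. C7 lies between them and can be set last from C8 through a tether. The acrylate, the glycidic ester, the Z-dienone and the 1,3-related esters (acyl migration) tolerate neither strong base nor strong nucleophiles nor prolonged acid, so they should appear late. The strained, bridged medium ring must be closed from a chain in which the Z geometry is already fixed. The feature that opens the problem is that C7, once the lactone is removed, is a plain methylene. The C7–C11 bond lies 1,5 to the α-carbon of an ester on O8, so C11/C12 can be delivered as a diazo ester and attached by C–H insertion.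

## Retrosynthesis

**C11=C13.** Target 33 is cut to the α-phosphono lactone 32 and formaldehyde. Against methylenation of an unsubstituted lactone enolate, the phosphonate lets the alkene form with carbonate base in the presence of two other esters. 32 lacks the Michael acceptor, and the forward Horner–Wadsworth–Emmons step only has to be mild.

**C7–C11 (key).** 32 is cut to the diazophosphonoacetate 31. Cutting the lactone C–O bond instead would leave an acetic acid branch on C7 and three contiguous stereocentres to carry through the ring synthesis. The C–H insertion cut removes one ring, one C–C bond and two stereocentres and makes C7 a CH2. The forward reaction must choose C7 over C9 and the C7 hydrogen that gives the trans fusion.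

**Ester order.** 31 comes from phosphonoacetate 30 by diazo transfer, 30 from alcohol 28 and acid 29, 28 from silyl ether 27, and 27 from alcohol 22 and epoxy acid 26. Acylating O6 first means each acylation meets a single free hydroxyl. This requires 22 to carry O6 free and O8 silylated.

**O–C3 of the furanone.** 22 comes from acetate 21, and 21 is opened at the C3–O bond to the α'-hydroxy ynone 20. The neighbouring cut to a 1,3-diketone would need another oxidation level and acid for dehydration, whereas the ynone needs only a π-acid. The bridged bicycle becomes a monocyclic cyclodecenynone.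

**C1–C2 ring closure.** 20 comes from propargylic diol 19, which is opened at C1–C2 to iodoalkyne aldehyde 18. Closure at C6–C7 by aldol would be reversible and hard for a medium ring. Closure at C4=C5 by metathesis would have to join a conjugated 1,1-disubstituted alkene. The alkynyl–aldehyde coupling is irreversible, selective for the aldehyde, tolerant of the free hydroxyl and the acetate, and joins two unhindered ends held near each other by the Z alkene. The forward step needs high dilution.

**C6–C7 and the C8 centre.** 18 is traced through 17, 16 and 15 to the anti-diol monoacetate 14, and 14 to aldol adduct 13, which is cut at C6–C7 into methyl ketone 11 and enal 6. The aldol sets C6 by reagent control. The Evans–Tishchenko reduction then sets C8 anti to C6 and leaves O6 as an acetate, so the O6/O8 differentiation needed later comes from the reduction itself.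

**Fragments.** Ketone 11 comes from (S)-2-methylglycidol 7 and isopropenylmagnesium bromide 8; the epoxide carries C10 and the acetonide masks O10 and O1 together. Enal 6 comes from but-2-yn-1-ol 1 and ethynyltrimethylsilane 4, with the Z geometry fixed by hydroalumination–iodination. Epoxy acid 26 comes from angelic acid 23 by reduction, Sharpless epoxidation and oxidation.

## Roads not taken

**Alternative 1:** The cut is at C6–C7 and C11–C13 on a small lactone. Lithium tris(methylthio)methanide would add to the butenolide A1 anti to its C8 substituent, and the lactone enolate would be trapped by dimethylmethyleneammonium iodide to give A2. This fixes C7 relative to C8 by a simple steric argument and installs a robust latent acrylate in one flask. In that respect it is better than the chosen plan, where C7 depends on which C–H bond the carbenoid picks. Its weak points are that no ring is closed and that A2 holds only C6–C9 and C11–C13. The ten-membered ring, the furanone, the Z alkene, C6 and C10 would all have to be built around a base-sensitive lactone, with the orthothioester first unmasked to a C6 carbonyl. Against its certainty at C7, the chosen plan sets a C7 that needs no handle, a lactone that never passes through the macrocyclisation, and fewer protecting-group operations.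

**Alternative 2:** The cut is at O–C10 and C9–C10. A copper carbenoid from the diazoketone A3 would be captured by the ring oxygen, and the oxonium ylide would undergo a [2,3] shift through the C7 vinyl group to give A4. This closes the oxa-bridge and the ten-membered ring and sets the C10 quaternary centre in one step. For ring construction it is better than the chosen plan, which spends separate steps on macrocyclisation and furanone closure. Its weak points lie after the key step. A4 has a C7=C8 alkene that must be converted regio- and stereoselectively into the C8 carbinol beside a second ring alkene, and C2–C3 must be dehydrogenated to the furanone. A3 needs a 2,6-cis dihydropyran with three stereocentres, and [1,2] shift and alkene geometry are known risks of such ylides. The chosen plan sets against this that O6 and O8 are in place with a reliable 1,3-anti relay before any ring is closed, and that no two ring alkenes have to be told apart.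

**Alternative 3:** The cut is at C4=C5. The eleven-membered sulfone A5 would be α-halogenated in situ, closed to the episulfone and would lose SO2 to give A6. The ring is first closed as a larger, easier ring through sulfur, and the contraction delivers the Z alkene under ring control. This is gentler than the strained C1–C2 closure of the chosen plan. Its weak points are the strongly basic, halogenating conditions on a substrate with a furanone and a free C6 hydroxyl β to the sulfone, and the uncertain site of halogenation. The C7 branch, with three contiguous stereocentres C6–C8, must be built before the ring. At least four further steps are needed to turn the allylic silyl ether into the lactone. The chosen plan sets against the easier ring closure that its Z alkene is fixed in the first step and that C7 stays a methylene until the end.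

Key step: step 24

Assumptions: (S)-2-methylglycidol 7 is taken as a catalogue compound. Macrocyclic intermediates are named with the target numbering defined above. Compound 19 forms as both C1 epimers, and its SMILES leaves C1 open.

## Steps

Step 1
Reactants: 1 but-2-yn-1-ol
Product: 3 (Z)-3-iodobut-2-en-1-ol, via cyclic alkenylaluminate 2 (not isolated)
Conditions: NaAlH2(OCH2CH2OMe)2, THF, 0 → 25 °C; then I2, THF, −78 → 0 °C
Reagents that add atoms: iodine, II
Why: Alkoxide-directed trans-hydroalumination of the propargylic alcohol puts aluminium on C4 in a five-membered alanate, and iodinolysis with retention gives the Z iodide, which fixes the C4=C5 geometry of the target.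

Step 2
Reactants: 3 (Z)-3-iodobut-2-en-1-ol; 4 ethynyltrimethylsilane
Product: 5 (Z)-3-methyl-5-(trimethylsilyl)pent-2-en-4-yn-1-ol
Conditions: Pd(PPh3)2Cl2 (2 mol %), CuI (4 mol %), Et3N, THF, 25 °C
Reagents that add atoms: none
Why: Sonogashira coupling of an alkenyl iodide proceeds with retention of alkene geometry and tolerates the free allylic alcohol.

Step 3
Reactants: 5 (Z)-3-methyl-5-(trimethylsilyl)pent-2-en-4-yn-1-ol
Product: 6 (Z)-3-methyl-5-(trimethylsilyl)pent-2-en-4-ynal
Conditions: MnO2 (activated, excess), CH2Cl2, 25 °C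
Reagents that add atoms: none
Why: Neutral allylic oxidation with MnO2 gives the enal without acid or base that could isomerise the Z alkene; the aldehyde is used directly.

Step 4
Reactants: 7 (S)-2-methylglycidol; 8 isopropenylmagnesium bromide
Product: 9 (2R)-2,4-dimethylpent-4-ene-1,2-diol
Conditions: CuI (10 mol %), THF, −30 → 0 °C (3 equiv of 8); aq. NH4Cl
Reagents that add atoms: none
Why: Copper-catalysed Grignard opening occurs at the unsubstituted epoxide carbon, so the C10–O bond is untouched and the quaternary centre keeps its configuration; the isopropenyl group is a masked acetyl.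

Step 5
Reactants: 9 (2R)-2,4-dimethylpent-4-ene-1,2-diol
Product: 10 (4R)-2,2,4-trimethyl-4-(2-methylprop-2-en-1-yl)-1,3-dioxolane
Conditions: Me2C(OMe)2, PPTS (cat.), CH2Cl2, 25 °C
Reagents that add atoms: 2,2-dimethoxypropane, COC(C)(C)OC
Why: Acid-catalysed acetal exchange gives the five-membered acetonide, which protects the tertiary and the primary hydroxyl in one group.

Step 6
Reactants: 10 (4R)-2,2,4-trimethyl-4-(2-methylprop-2-en-1-yl)-1,3-dioxolane
Product: 11 1-[(4R)-2,2,4-trimethyl-1,3-dioxolan-4-yl]propan-2-one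
Conditions: OsO4 (2 mol %), NaIO4, 2,6-lutidine, dioxane/H2O (3:1), 25 °C
Reagents that add atoms: sodium periodate, [Na+].[O-]I(=O)(=O)=O
Why: Lemieux–Johnson cleavage of the 1,1-disubstituted alkene gives the methyl ketone; the buffered medium leaves the acetonide intact.

Step 7
Reactants: 11 1-[(4R)-2,2,4-trimethyl-1,3-dioxolan-4-yl]propan-2-one; 6 (Z)-3-methyl-5-(trimethylsilyl)pent-2-en-4-ynal
Product: 13 (4R,5Z)-4-hydroxy-6-methyl-1-[(4R)-2,2,4-trimethyl-1,3-dioxolan-4-yl]-8-(trimethylsilyl)oct-5-en-7-yn-2-one, via enol diisopinocampheylborinate 12 (not isolated)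
Conditions: (−)-Ipc2BCl, Et3N, Et2O, 0 °C; 6, −78 → −20 °C; then H2O2, pH 7 buffer, MeOH, 0 °C
Reagents that add atoms: none
Why: Paterson boron aldol: the amine and Ipc2BCl enolise the ketone on the methyl side, and the isopinocampheyl ligands direct the enolate to the Re face of the enal, which sets C6 as R by reagent control. The level of control is moderate for methyl ketones, and the minor C6 epimer is a diastereomer removable by chromatography.

Step 8
Reactants: 13 (4R,5Z)-4-hydroxy-6-methyl-1-[(4R)-2,2,4-trimethyl-1,3-dioxolan-4-yl]-8-(trimethylsilyl)oct-5-en-7-yn-2-one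
Product: 14 (3Z,5R,7R)-7-hydroxy-3-methyl-8-[(4R)-2,2,4-trimethyl-1,3-dioxolan-4-yl]-1-(trimethylsilyl)oct-3-en-1-yn-5-yl acetate
Conditions: SmI2 (30 mol %), MeCHO (6 equiv), THF, −10 °C
Reagents that add atoms: acetaldehyde, CC=O
Why: Evans–Tishchenko reduction: the samarium-bound hemiacetal of O6 with acetaldehyde delivers hydride to the C8 ketone through a chair-like bicyclic transition state, which gives the 1,3-anti alcohol (8R) and leaves O6 as the acetate.

Step 9
Reactants: 14 (3Z,5R,7R)-7-hydroxy-3-methyl-8-[(4R)-2,2,4-trimethyl-1,3-dioxolan-4-yl]-1-(trimethylsilyl)oct-3-en-1-yn-5-yl acetate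
Product: 15 (3Z,5R,7R)-7-[(tert-butyldimethylsilyl)oxy]-3-methyl-8-[(4R)-2,2,4-trimethyl-1,3-dioxolan-4-yl]-1-(trimethylsilyl)oct-3-en-1-yn-5-yl acetate
Conditions: TBSOTf, 2,6-lutidine, CH2Cl2, −78 °C
Reagents that add atoms: tert-butyldimethylsilyl trifluoromethanesulfonate, CC(C)(C)[Si](C)(C)OS(=O)(=O)C(F)(F)F
Why: Fast silylation under non-nucleophilic conditions caps O8 before the acetate can migrate from O6.

Step 10
Reactants: 15 (3Z,5R,7R)-7-[(tert-butyldimethylsilyl)oxy]-3-methyl-8-[(4R)-2,2,4-trimethyl-1,3-dioxolan-4-yl]-1-(trimethylsilyl)oct-3-en-1-yn-5-yl acetate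
Product: 16 (3Z,5R,7R)-7-[(tert-butyldimethylsilyl)oxy]-1-iodo-3-methyl-8-[(4R)-2,2,4-trimethyl-1,3-dioxolan-4-yl]oct-3-en-1-yn-5-yl acetate
Conditions: NIS, AgNO3 (10 mol %), acetone, 25 °C, dark
Reagents that add atoms: N-iodosuccinimide, O=C1CCC(=O)N1I
Why: Silver-catalysed iododesilylation converts the alkynylsilane directly into the 1-iodoalkyne under neutral conditions that leave the alkene, acetate, silyl ether and acetonide untouched.

Step 11
Reactants: 16 (3Z,5R,7R)-7-[(tert-butyldimethylsilyl)oxy]-1-iodo-3-methyl-8-[(4R)-2,2,4-trimethyl-1,3-dioxolan-4-yl]oct-3-en-1-yn-5-yl acetate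
Product: 17 (3Z,5R,7R,9R)-7-[(tert-butyldimethylsilyl)oxy]-9,10-dihydroxy-1-iodo-3,9-dimethyldec-3-en-1-yn-5-yl acetate
Conditions: PPTS (0.3 equiv), MeOH, 40 °C
Reagents that add atoms: none
Why: Mild acetal exchange removes the terminal acetonide; a secondary TBS ether and an acetate are stable to PPTS in methanol.

Step 12
Reactants: 17 (3Z,5R,7R,9R)-7-[(tert-butyldimethylsilyl)oxy]-9,10-dihydroxy-1-iodo-3,9-dimethyldec-3-en-1-yn-5-yl acetate
Product: 18 (3Z,5R,7R,9R)-7-[(tert-butyldimethylsilyl)oxy]-9-hydroxy-1-iodo-3,9-dimethyl-10-oxodec-3-en-1-yn-5-yl acetate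
Conditions: SO3·pyridine, DMSO, iPr2NEt, CH2Cl2, 0 °C
Reagents that add atoms: none
Why: Parikh–Doering oxidation converts only the primary alcohol and does not cleave the 1,2-diol; the α-carbon is quaternary, so the aldehyde cannot epimerise or enolise.

Step 13
Reactants: 18 (3Z,5R,7R,9R)-7-[(tert-butyldimethylsilyl)oxy]-9-hydroxy-1-iodo-3,9-dimethyl-10-oxodec-3-en-1-yn-5-yl acetate
Product: 19 (4Z,6R,8R,10R)-8-[(tert-butyldimethylsilyl)oxy]-1,10-dihydroxy-4,10-dimethylcyclodec-4-en-2-yn-6-yl acetate (target numbering, both C1 epimers)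
Conditions: CrCl2 (10 equiv), NiCl2 (1 mol % of CrCl2), THF, 25 °C, 0.002 M, slow addition
Reagents that add atoms: none
Why: Intramolecular Nozaki–Hiyama–Kishi coupling: the alkynylchromium species (trivalent chromium) formed from the iodoalkyne adds only to the aldehyde and tolerates the free hydroxyl and the ester. This closure is known for ten-membered enediyne rings, and the Z alkene holds the chain ends on the same side. The C1 configuration is irrelevant because C1 is oxidised next.

Step 14
Reactants: 19 (4Z,6R,8R,10R)-8-[(tert-butyldimethylsilyl)oxy]-1,10-dihydroxy-4,10-dimethylcyclodec-4-en-2-yn-6-yl acetate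
Product: 20 (4Z,6R,8R,10R)-8-[(tert-butyldimethylsilyl)oxy]-10-hydroxy-4,10-dimethyl-1-oxocyclodec-4-en-2-yn-6-yl acetate (target numbering)
Conditions: IBX, DMSO, 25 °C
Reagents that add atoms: none
Why: IBX oxidises the secondary propargylic alcohol of a 1,2-diol to the α-hydroxy ketone without glycol cleavage; both C1 epimers converge on one ynone.

Step 15
Reactants: 20 (4Z,6R,8R,10R)-8-[(tert-butyldimethylsilyl)oxy]-10-hydroxy-4,10-dimethyl-1-oxocyclodec-4-en-2-yn-6-yl acetate
Product: 21 (4Z,6R,8R,10R)-8-[(tert-butyldimethylsilyl)oxy]-3,10-epoxy-4,10-dimethyl-1-oxocyclodeca-2,4-dien-6-yl acetate (target numbering; the 3,10-oxygen bridge completes the 3(2H)-furanone)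
Conditions: (Ph3P)AuCl (5 mol %), AgOTf (5 mol %), toluene, 25 °C
Reagents that add atoms: none
Why: Cationic monovalent gold activates the ynone alkyne for 5-endo-dig attack by the C10 hydroxyl (the known cycloisomerisation of α'-hydroxy ynones to 3(2H)-furanones), and protodeauration gives the bridged furanone. O6 is kept as the acetate so that it cannot compete for C3.

Step 16
Reactants: 21 (4Z,6R,8R,10R)-8-[(tert-butyldimethylsilyl)oxy]-3,10-epoxy-4,10-dimethyl-1-oxocyclodeca-2,4-dien-6-yl acetate
Product: 22 (4Z,6R,8R,10R)-8-[(tert-butyldimethylsilyl)oxy]-3,10-epoxy-6-hydroxy-4,10-dimethylcyclodeca-2,4-dien-1-one (target numbering)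
Conditions: K2CO3, MeOH, 0 °C
Reagents that add atoms: none
Why: Carbonate-catalysed methanolysis removes the only ester in the molecule; 3(2H)-furanones and secondary TBS ethers are stable to these conditions.

Step 17
Reactants: 23 angelic acid
Product: 24 (Z)-2-methylbut-2-en-1-ol
Conditions: LiAlH4, Et2O, 0 °C
Reagents that add atoms: none
Why: Hydride reduction of the β-alkyl-substituted enoic acid is a 1,2-reduction that leaves the Z alkene unchanged.

Step 18
Reactants: 24 (Z)-2-methylbut-2-en-1-ol
Product: 25 [(2S,3R)-2,3-dimethyloxiran-2-yl]methanol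
Conditions: Ti(OiPr)4 (10 mol %), L-(+)-diethyl tartrate (12 mol %), t-BuOOH, 4 Å MS, CH2Cl2, −20 °C
Reagents that add atoms: tert-butyl hydroperoxide, CC(C)(C)OO
Why: Sharpless asymmetric epoxidation: the L-(+)-tartrate complex delivers oxygen to the alkene face that gives the (2S,3R) epoxy alcohol, and the Z geometry is carried over as the cis relation of CH2OH and the C3 methyl.

Step 19
Reactants: 25 [(2S,3R)-2,3-dimethyloxiran-2-yl]methanol
Product: 26 (2R,3R)-2,3-dimethyloxirane-2-carboxylic acid
Conditions: RuCl3·H2O (2 mol %), NaIO4, CCl4/MeCN/H2O, 25 °C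
Reagents that add atoms: water, O
Why: Catalytic RuO4 oxidation takes the primary epoxy alcohol to the glycidic acid without touching the epoxide; the descriptor at C2 changes from S to R only because the priorities change.

Step 20
Reactants: 22 (4Z,6R,8R,10R)-8-[(tert-butyldimethylsilyl)oxy]-3,10-epoxy-6-hydroxy-4,10-dimethylcyclodeca-2,4-dien-1-one; 26 (2R,3R)-2,3-dimethyloxirane-2-carboxylic acid
Product: 27 (4Z,6R,8R,10R)-8-[(tert-butyldimethylsilyl)oxy]-3,10-epoxy-4,10-dimethyl-1-oxocyclodeca-2,4-dien-6-yl (2R,3R)-2,3-dimethyloxirane-2-carboxylate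
Conditions: 2-methyl-6-nitrobenzoic anhydride, Et3N, DMAP, CH2Cl2, 25 °C
Reagents that add atoms: none
Why: Shiina esterification activates the hindered acid as a mixed anhydride and DMAP transfers the acyl group to O6, the only free hydroxyl; the acid has no α-hydrogen and cannot epimerise.

Step 21
Reactants: 27 (4Z,6R,8R,10R)-8-[(tert-butyldimethylsilyl)oxy]-3,10-epoxy-4,10-dimethyl-1-oxocyclodeca-2,4-dien-6-yl (2R,3R)-2,3-dimethyloxirane-2-carboxylate
Product: 28 (4Z,6R,8R,10R)-3,10-epoxy-8-hydroxy-4,10-dimethyl-1-oxocyclodeca-2,4-dien-6-yl (2R,3R)-2,3-dimethyloxirane-2-carboxylate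
Conditions: HF·pyridine, pyridine, THF, 0 → 25 °C
Reagents that add atoms: none
Why: Buffered HF cleaves the silyl ether without base, so the O6 ester does not migrate to O8; the epoxide of a glycidic ester is deactivated toward acid opening.

Step 22
Reactants: 28 (4Z,6R,8R,10R)-3,10-epoxy-8-hydroxy-4,10-dimethyl-1-oxocyclodeca-2,4-dien-6-yl (2R,3R)-2,3-dimethyloxirane-2-carboxylate; 29 diethylphosphonoacetic acid
Product: 30 (4Z,6R,8R,10R)-8-{[2-(diethoxyphosphoryl)acetyl]oxy}-3,10-epoxy-4,10-dimethyl-1-oxocyclodeca-2,4-dien-6-yl (2R,3R)-2,3-dimethyloxirane-2-carboxylate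
Conditions: DCC, DMAP (cat.), CH2Cl2, 0 → 25 °C
Reagents that add atoms: none
Why: Steglich esterification of the single free secondary alcohol with an unhindered acid.

Step 23
Reactants: 30 (4Z,6R,8R,10R)-8-{[2-(diethoxyphosphoryl)acetyl]oxy}-3,10-epoxy-4,10-dimethyl-1-oxocyclodeca-2,4-dien-6-yl (2R,3R)-2,3-dimethyloxirane-2-carboxylate
Product: 31 (4Z,6R,8R,10R)-8-{[2-diazo-2-(diethoxyphosphoryl)acetyl]oxy}-3,10-epoxy-4,10-dimethyl-1-oxocyclodeca-2,4-dien-6-yl (2R,3R)-2,3-dimethyloxirane-2-carboxylate
Conditions: p-ABSA, DBU, MeCN, 0 °C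
Reagents that add atoms: 4-acetamidobenzenesulfonyl azide, CC(=O)Nc1ccc(cc1)S(=O)(=O)N=[N+]=[N-]
Why: Regitz diazo transfer to the doubly activated methylene of the phosphonoacetate; the other ester has no α-hydrogen and the furanone is not enolisable.

Step 24
Reactants: 31 (4Z,6R,8R,10R)-8-{[2-diazo-2-(diethoxyphosphoryl)acetyl]oxy}-3,10-epoxy-4,10-dimethyl-1-oxocyclodeca-2,4-dien-6-yl (2R,3R)-2,3-dimethyloxirane-2-carboxylate
Product: 32 (6S,7R,8S,10R,11R)-11-(diethoxyphosphoryl) trans-fused 12,8-lactone of the furanone-bridged cyclodecene bearing the (2R,3R)-epoxyangelate on O6 (target numbering)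
Conditions: Rh2(OAc)4 (2 mol %), ClCH2CH2Cl, reflux, slow addition of 31
Reagents that add atoms: none
Why: Rh2(OAc)4 (divalent rhodium) takes up the diazo carbon and expels N2, giving an electrophilic acceptor/acceptor carbenoid at C11 that inserts into a C7–H bond through a concerted three-centre transition state. The closest known reaction type is the dirhodium-catalysed 1,5 C–H insertion of alkyl diazophosphonoacetates to α-phosphono-γ-butyrolactones. The five-membered lactone closes by C7–C11 bond formation across the O8 ester tether, which is the normal 1,5 mode for this tether. C7 forms with retention at the hydrogen that is replaced: in the ring conformer with C6 and C9 anti about C7–C8 only one C7 hydrogen is gauche to O8, and its replacement gives the trans fusion (7R). C11 is epimerisable and should settle with the phosphonate trans to the C6 branch (11R); it is erased in step 25. The step needs C7 over C9: C9 is neopentylic and lies β to both the furanone oxygen and the C1 carbonyl on C10, so it is more hindered and more deactivated than C7, which has one β-acyloxy group besides the tether. The O6 ester deactivates the allylic C6–H and so blocks six-membered closure, and four-membered closure at C8–H is disfavoured for this carbenoid class. Both ring alkenes are conjugated and electron-poor and the epoxide oxygen is remote, so cyclopropanation and ylide formation should not compete.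

Step 25
Reactants: 32 (6S,7R,8S,10R,11R)-11-(diethoxyphosphoryl) trans-fused 12,8-lactone bearing the epoxyangelate on O6
Product: 33 target (CNP0258430.3), (6S,7R,8S,10R)-configured α-methylene lactone with the (2R,3R)-epoxyangelate on O6
Conditions: aq. CH2O (37 %), K2CO3, THF, 0 → 25 °C
Reagents that add atoms: formaldehyde, C=O
Why: Horner–Wadsworth–Emmons reaction of the phosphonate-stabilised lactone anion with formaldehyde installs C13 and removes the C11 stereocentre; carbonate is mild enough for both esters and the furanone.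

## Compound list

1 | but-2-yn-1-ol | CC#CCO | starting material
2 | sodium 2,2-bis(2-methoxyethoxy)-3-methyl-2,5-dihydro-1,2-oxaaluminol-2-uide (cyclic alkenylaluminate) | CC1=CCO[Al-]1(OCCOC)OCCOC.[Na+] | intermediate
3 | (Z)-3-iodobut-2-en-1-ol | C/C(I)=C/CO | intermediate
4 | ethynyltrimethylsilane | C#C[Si](C)(C)C | starting material
5 | (Z)-3-methyl-5-(trimethylsilyl)pent-2-en-4-yn-1-ol | C[Si](C)(C)C#C/C(C)=C\CO | intermediate
6 | (Z)-3-methyl-5-(trimethylsilyl)pent-2-en-4-ynal | C[Si](C)(C)C#C/C(C)=C\C=O | intermediate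
7 | (S)-2-methylglycidol, [(2S)-2-methyloxiran-2-yl]methanol | OC[C@@]1(C)CO1 | starting material
8 | isopropenylmagnesium bromide | C=C(C)[Mg]Br | starting material
9 | (2R)-2,4-dimethylpent-4-ene-1,2-diol | C=C(C)C[C@@](C)(O)CO | intermediate
10 | (4R)-2,2,4-trimethyl-4-(2-methylprop-2-en-1-yl)-1,3-dioxolane | C=C(C)C[C@]1(C)COC(C)(C)O1 | intermediate
11 | 1-[(4R)-2,2,4-trimethyl-1,3-dioxolan-4-yl]propan-2-one | CC(=O)C[C@]1(C)COC(C)(C)O1 | intermediate
12 | bis[(−)-isopinocampheyl]boron enolate of 11 (O-borylated on the methyl side) | C=C(OB([C@@H]1C[C@@H]2C[C@H]([C@H]1C)C2(C)C)[C@@H]1C[C@@H]2C[C@H]([C@H]1C)C2(C)C)C[C@]1(C)COC(C)(C)O1 | intermediate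
13 | (4R,5Z)-4-hydroxy-6-methyl-1-[(4R)-2,2,4-trimethyl-1,3-dioxolan-4-yl]-8-(trimethylsilyl)oct-5-en-7-yn-2-one | C[Si](C)(C)C#C/C(C)=C\[C@H](O)CC(=O)C[C@]1(C)COC(C)(C)O1 | intermediate
14 | (3Z,5R,7R)-7-hydroxy-3-methyl-8-[(4R)-2,2,4-trimethyl-1,3-dioxolan-4-yl]-1-(trimethylsilyl)oct-3-en-1-yn-5-yl acetate | C[Si](C)(C)C#C/C(C)=C\[C@H](OC(C)=O)C[C@@H](O)C[C@]1(C)COC(C)(C)O1 | intermediate
15 | (3Z,5R,7R)-7-[(tert-butyldimethylsilyl)oxy]-3-methyl-8-[(4R)-2,2,4-trimethyl-1,3-dioxolan-4-yl]-1-(trimethylsilyl)oct-3-en-1-yn-5-yl acetate | C[Si](C)(C)C#C/C(C)=C\[C@H](OC(C)=O)C[C@@H](O[Si](C)(C)C(C)(C)C)C[C@]1(C)COC(C)(C)O1 | intermediate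
16 | (3Z,5R,7R)-7-[(tert-butyldimethylsilyl)oxy]-1-iodo-3-methyl-8-[(4R)-2,2,4-trimethyl-1,3-dioxolan-4-yl]oct-3-en-1-yn-5-yl acetate | IC#C/C(C)=C\[C@H](OC(C)=O)C[C@@H](O[Si](C)(C)C(C)(C)C)C[C@]1(C)COC(C)(C)O1 | intermediate
17 | (3Z,5R,7R,9R)-7-[(tert-butyldimethylsilyl)oxy]-9,10-dihydroxy-1-iodo-3,9-dimethyldec-3-en-1-yn-5-yl acetate | IC#C/C(C)=C\[C@H](OC(C)=O)C[C@@H](O[Si](C)(C)C(C)(C)C)C[C@@](C)(O)CO | intermediate
18 | (3Z,5R,7R,9R)-7-[(tert-butyldimethylsilyl)oxy]-9-hydroxy-1-iodo-3,9-dimethyl-10-oxodec-3-en-1-yn-5-yl acetate | IC#C/C(C)=C\[C@H](OC(C)=O)C[C@@H](O[Si](C)(C)C(C)(C)C)C[C@@](C)(O)C=O | intermediate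
19 | (4Z,6R,8R,10R)-8-[(tert-butyldimethylsilyl)oxy]-1,10-dihydroxy-4,10-dimethylcyclodec-4-en-2-yn-6-yl acetate (target numbering, C1 epimers) | OC1C#C/C(C)=C\[C@H](OC(C)=O)C[C@@H](O[Si](C)(C)C(C)(C)C)C[C@@]1(C)O | intermediate
20 | (4Z,6R,8R,10R)-8-[(tert-butyldimethylsilyl)oxy]-10-hydroxy-4,10-dimethyl-1-oxocyclodec-4-en-2-yn-6-yl acetate (target numbering) | O=C1C#C/C(C)=C\[C@H](OC(C)=O)C[C@@H](O[Si](C)(C)C(C)(C)C)C[C@@]1(C)O | intermediate
21 | (4Z,6R,8R,10R)-8-[(tert-butyldimethylsilyl)oxy]-3,10-epoxy-4,10-dimethyl-1-oxocyclodeca-2,4-dien-6-yl acetate (furanone-bridged, target numbering) | CC(C)(C)[Si](C)(C)O[C@H]1C[C@@]2(C)OC(=CC2=O)/C(C)=C\[C@H](OC(C)=O)C1 | intermediate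
22 | (4Z,6R,8R,10R)-8-[(tert-butyldimethylsilyl)oxy]-3,10-epoxy-6-hydroxy-4,10-dimethylcyclodeca-2,4-dien-1-one (target numbering) | CC(C)(C)[Si](C)(C)O[C@H]1C[C@@]2(C)OC(=CC2=O)/C(C)=C\[C@H](O)C1 | intermediate
23 | angelic acid, (Z)-2-methylbut-2-enoic acid | C/C=C(/C)C(=O)O | starting material
24 | (Z)-2-methylbut-2-en-1-ol | C/C=C(/C)CO | intermediate
25 | [(2S,3R)-2,3-dimethyloxiran-2-yl]methanol | OC[C@]1(C)O[C@@H]1C | intermediate
26 | (2R,3R)-2,3-dimethyloxirane-2-carboxylic acid | OC(=O)[C@]1(C)O[C@@H]1C | intermediate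
27 | (4Z,6R,8R,10R)-8-[(tert-butyldimethylsilyl)oxy]-3,10-epoxy-4,10-dimethyl-1-oxocyclodeca-2,4-dien-6-yl (2R,3R)-2,3-dimethyloxirane-2-carboxylate | CC(C)(C)[Si](C)(C)O[C@H]1C[C@@]2(C)OC(=CC2=O)/C(C)=C\[C@H](OC(=O)[C@]3(C)O[C@@H]3C)C1 | intermediate
28 | (4Z,6R,8R,10R)-3,10-epoxy-8-hydroxy-4,10-dimethyl-1-oxocyclodeca-2,4-dien-6-yl (2R,3R)-2,3-dimethyloxirane-2-carboxylate | O[C@H]1C[C@@]2(C)OC(=CC2=O)/C(C)=C\[C@H](OC(=O)[C@]3(C)O[C@@H]3C)C1 | intermediate
29 | diethylphosphonoacetic acid, 2-(diethoxyphosphoryl)acetic acid | CCOP(=O)(OCC)CC(=O)O | starting material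
30 | (4Z,6R,8R,10R)-8-{[2-(diethoxyphosphoryl)acetyl]oxy}-3,10-epoxy-4,10-dimethyl-1-oxocyclodeca-2,4-dien-6-yl (2R,3R)-2,3-dimethyloxirane-2-carboxylate | CCOP(=O)(OCC)CC(=O)O[C@H]1C[C@@]2(C)OC(=CC2=O)/C(C)=C\[C@H](OC(=O)[C@]3(C)O[C@@H]3C)C1 | intermediate
31 | (4Z,6R,8R,10R)-8-{[2-diazo-2-(diethoxyphosphoryl)acetyl]oxy}-3,10-epoxy-4,10-dimethyl-1-oxocyclodeca-2,4-dien-6-yl (2R,3R)-2,3-dimethyloxirane-2-carboxylate | CCOP(=O)(OCC)C(=[N+]=[N-])C(=O)O[C@H]1C[C@@]2(C)OC(=CC2=O)/C(C)=C\[C@H](OC(=O)[C@]3(C)O[C@@H]3C)C1 | intermediate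
32 | (6S,7R,8S,10R,11R)-11-(diethoxyphosphoryl) trans-fused 12,8-lactone of the furanone-bridged cyclodecene, O6 (2R,3R)-epoxyangelate | CCOP(=O)(OCC)[C@H]1C(=O)O[C@H]2C[C@@]3(C)OC(=CC3=O)/C(C)=C\[C@H](OC(=O)[C@]4(C)O[C@@H]4C)[C@H]12 | intermediate
33 | CNP0258430.3, (6S,7R,8S,10R)-α-methylene lactone with O6 (2R,3R)-epoxyangelate | C=C1C(=O)O[C@H]2C[C@@]3(C)OC(=CC3=O)/C(C)=C\[C@H](OC(=O)[C@]3(C)O[C@@H]3C)[C@H]12 | target

## Step count and least certain steps

Total: 25 steps. Longest linear sequence: 19 steps (steps 4–16 and 20–25, or equally steps 1–3, 7–16 and 20–25).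

**Step 24 (key step).** The carbenoid may insert into the wrong C–H bond, either at C9 or at the C7 hydrogen that gives the cis-fused lactone. The competing methylene sites differ only modestly, and the choice between the two C7 hydrogens depends on the ring conformation. The fallback sets out from 28 and comes back at 33. 28 is acylated with bromoacetyl bromide and pyridine to the C8 bromoacetate F1. N,N'-ditosylhydrazine and DBU convert this into the C8 diazoacetate F2. The acceptor-only carbenoid from F2 is generated with a chiral dirhodium carboxamidate, Rh2(5S-MEPY)4 or its enantiomer, whichever is matched. This catalyst class controls site and diastereoselectivity in γ-lactone formation from secondary alkyl diazoacetates, and should give the C11-unsubstituted trans-lactone F3. LiHMDS and dimethylmethyleneammonium iodide then give the Mannich base F4. Methyl iodide quaternises it to the ammonium iodide F5, and NaHCO3 eliminates trimethylamine to give 33.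

**Step 13.** Oligomerisation and protodeiodination may outrun ring closure, because the ten-membered enyne ring is strained and the chain ends must meet at high dilution. The fallback moves the ring closure to C4=C5. It sets out from 11 and comes back at 21.
- The (−)-Ipc2BCl aldol of 11 with acrolein gives the vinyl carbinol F6.
- SmI2 and acetaldehyde give the anti monoacetate F7, and TBSOTf gives the silyl ether F8.
- PPTS in methanol gives the diol F9, and SO3·pyridine/DMSO gives the hydroxy aldehyde F10.
- The lithium acetylide of 2-methylbut-1-en-3-yne adds to F10 to give the propargylic diol F11.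
- IBX gives the ynone F12, and (Ph3P)AuCl/AgOTf closes the furanone diene F13.
- Ring-closing metathesis of F13 with the second-generation Grubbs catalyst, in which the ring allows only the Z alkene, gives 21.

**Step 7.** Facial selectivity at the aldehyde may be poor, because reagent control by isopinocampheyl ligands is only moderate for methyl ketone enolates and the remote C10 centre gives no help. The fallback sets out from 11 and comes back at 13. LDA and Me3SiCl at −78 °C give the trimethylsilyl enol ether F14. F14 is added to 6 under SiCl4 activated by a chiral binaphthyldiamine-derived bisphosphoramide. This is a Lewis-base-catalysed Mukaiyama aldol through an open transition state, and the catalyst enantiomer is chosen for Re-face addition. Aqueous work-up returns 13.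

**Step 15.** π-Activation may be diverted into other cyclisation or acyloxy-migration pathways of the enyne acetate, or closure may stall because C3 must bend out of line in a strained ring. The fallback sets out from 20 and comes back at 21. Diethylamine in ethanol adds to the ynone to give the β-(diethylamino)enone F15. Dilute acetic acid then closes the furanone by addition of the C10 hydroxyl and loss of diethylamine.

## Further compounds

F1 | step 24 | (4Z,6R,8R,10R)-8-(2-bromoacetoxy)-3,10-epoxy-4,10-dimethyl-1-oxocyclodeca-2,4-dien-6-yl (2R,3R)-2,3-dimethyloxirane-2-carboxylate | BrCC(=O)O[C@H]1C[C@@]2(C)OC(=CC2=O)/C(C)=C\[C@H](OC(=O)[C@]3(C)O[C@@H]3C)C1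
F2 | step 24 | (4Z,6R,8R,10R)-8-(2-diazoacetoxy)-3,10-epoxy-4,10-dimethyl-1-oxocyclodeca-2,4-dien-6-yl (2R,3R)-2,3-dimethyloxirane-2-carboxylate | [N-]=[N+]=CC(=O)O[C@H]1C[C@@]2(C)OC(=CC2=O)/C(C)=C\[C@H](OC(=O)[C@]3(C)O[C@@H]3C)C1
F3 | step 24 | (6S,7R,8S,10R)-trans-fused 12,8-lactone without C13, O6 (2R,3R)-epoxyangelate | C1C(=O)O[C@H]2C[C@@]3(C)OC(=CC3=O)/C(C)=C\[C@H](OC(=O)[C@]4(C)O[C@@H]4C)[C@H]12
F4 | step 24 | (6S,7R,8S,10R,11S)-11-[(dimethylamino)methyl] trans-fused 12,8-lactone, O6 (2R,3R)-epoxyangelate | CN(C)C[C@H]1C(=O)O[C@H]2C[C@@]3(C)OC(=CC3=O)/C(C)=C\[C@H](OC(=O)[C@]4(C)O[C@@H]4C)[C@H]12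
F5 | step 24 | (6S,7R,8S,10R,11S)-11-[(trimethylammonio)methyl] trans-fused 12,8-lactone iodide, O6 (2R,3R)-epoxyangelate | C[N+](C)(C)C[C@H]1C(=O)O[C@H]2C[C@@]3(C)OC(=CC3=O)/C(C)=C\[C@H](OC(=O)[C@]4(C)O[C@@H]4C)[C@H]12.[I-]
F6 | step 13 | (4R)-4-hydroxy-1-[(4R)-2,2,4-trimethyl-1,3-dioxolan-4-yl]hex-5-en-2-one | C=C[C@H](O)CC(=O)C[C@]1(C)COC(C)(C)O1
F7 | step 13 | (3R,5R)-5-hydroxy-6-[(4R)-2,2,4-trimethyl-1,3-dioxolan-4-yl]hex-1-en-3-yl acetate | C=C[C@H](OC(C)=O)C[C@@H](O)C[C@]1(C)COC(C)(C)O1
F8 | step 13 | (3R,5R)-5-[(tert-butyldimethylsilyl)oxy]-6-[(4R)-2,2,4-trimethyl-1,3-dioxolan-4-yl]hex-1-en-3-yl acetate | C=C[C@H](OC(C)=O)C[C@@H](O[Si](C)(C)C(C)(C)C)C[C@]1(C)COC(C)(C)O1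
F9 | step 13 | (3R,5R,7R)-5-[(tert-butyldimethylsilyl)oxy]-7,8-dihydroxy-7-methyloct-1-en-3-yl acetate | C=C[C@H](OC(C)=O)C[C@@H](O[Si](C)(C)C(C)(C)C)C[C@@](C)(O)CO
F10 | step 13 | (3R,5R,7R)-5-[(tert-butyldimethylsilyl)oxy]-7-hydroxy-7-methyl-8-oxooct-1-en-3-yl acetate | C=C[C@H](OC(C)=O)C[C@@H](O[Si](C)(C)C(C)(C)C)C[C@@](C)(O)C=O
F11 | step 13 | (3R,5R,7R)-5-[(tert-butyldimethylsilyl)oxy]-7,8-dihydroxy-7,11-dimethyldodeca-1,11-dien-9-yn-3-yl acetate (C8 epimers) | C=C[C@H](OC(C)=O)C[C@@H](O[Si](C)(C)C(C)(C)C)C[C@@](C)(O)C(O)C#CC(C)=C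
F12 | step 13 | (3R,5R,7R)-5-[(tert-butyldimethylsilyl)oxy]-7-hydroxy-7,11-dimethyl-8-oxododeca-1,11-dien-9-yn-3-yl acetate | C=C[C@H](OC(C)=O)C[C@@H](O[Si](C)(C)C(C)(C)C)C[C@@](C)(O)C(=O)C#CC(C)=C
F13 | step 13 | (3R,5R)-5-[(tert-butyldimethylsilyl)oxy]-6-[(2R)-2-methyl-3-oxo-5-(prop-1-en-2-yl)-2,3-dihydrofuran-2-yl]hex-1-en-3-yl acetate | C=C[C@H](OC(C)=O)C[C@@H](O[Si](C)(C)C(C)(C)C)C[C@@]1(C)OC(=CC1=O)C(C)=C
F14 | step 7 | trimethyl({3-[(4R)-2,2,4-trimethyl-1,3-dioxolan-4-yl]prop-1-en-2-yl}oxy)silane | C=C(O[Si](C)(C)C)C[C@]1(C)COC(C)(C)O1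
F15 | step 15 | (4Z,6R,8R,10R)-8-[(tert-butyldimethylsilyl)oxy]-3-(diethylamino)-10-hydroxy-4,10-dimethyl-1-oxocyclodeca-2,4-dien-6-yl acetate (target numbering) | O=C1C=C(N(CC)CC)/C(C)=C\[C@H](OC(C)=O)C[C@@H](O[Si](C)(C)C(C)(C)C)C[C@@]1(C)O
A1 | alternative 1 | (5R)-5-{[(tert-butyldimethylsilyl)oxy]methyl}furan-2(5H)-one | O=C1C=C[C@H](CO[Si](C)(C)C(C)(C)C)O1
A2 | alternative 1 | trans,trans-5-{[(tert-butyldimethylsilyl)oxy]methyl}-3-[(dimethylamino)methyl]-4-[tris(methylthio)methyl]dihydrofuran-2(3H)-one | CN(C)C[C@H]1C(=O)O[C@@H](CO[Si](C)(C)C(C)(C)C)[C@@H]1C(SC)(SC)SC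
A3 | alternative 2 | 3-diazo-1-{2,6-cis-5-[(tert-butyldimethylsilyl)oxy]-3-methyl-6-vinyl-5,6-dihydro-2H-pyran-2-yl}butan-2-one | CC(=[N+]=[N-])C(=O)C[C@H]1O[C@@H](C=C)[C@@H](O[Si](C)(C)C(C)(C)C)C=C1C
A4 | alternative 2 | dihydrofuranone-bridged Z,Z-cyclodecadiene (11-oxabicyclo[6.2.1]undecadienone) with C10 quaternary centre and C6 silyl ether | C[C@@]12C/C=C\[C@@H](O[Si](C)(C)C(C)(C)C)/C=C(C)\[C@@H](CC1=O)O2
A5 | alternative 3 | furanone-bridged eleven-membered cyclic sulfone (sulfur between C4 and C5) with free C6 hydroxyl, C8 silyl ether and C7 3-(silyloxy)prop-1-en-2-yl group | CC(C)(C)[Si](C)(C)O[C@H]1C[C@@]2(C)OC(=CC2=O)C(C)S(=O)(=O)C[C@H](O)[C@@H]1C(=C)CO[Si](C)(C)C(C)(C)C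
A6 | alternative 3 | furanone-bridged Z-cyclodecene with free C6 hydroxyl, C8 silyl ether and C7 3-(silyloxy)prop-1-en-2-yl group | CC(C)(C)[Si](C)(C)O[C@H]1C[C@@]2(C)OC(=CC2=O)/C(C)=C\[C@H](O)[C@@H]1C(=C)CO[Si](C)(C)C(C)(C)C
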